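The numbers in the tables were computed for substances that don't exist; scatter was added.

A mole per litre was my unit: I booked one of reagent against each one of product. The new flasks were to be ranked, and two earlier runs were known.

| flask | substrate | reagent | capture agent | remark | time |
|---|---|---|---|---|---|
| maple | 0.48 M | 0.84 M (in portions, 4) | 0.040 M | run made earlier; portions every 25 min |  |
| alder | 1.1 M | 0.84 M (in portions, 4) | 0.040 M | run made earlier; portions every 25 min |  |
| Tuesday's | 0.40 M | 0.840 M (in portions, 4) | 0.0400 M | the portions of reagent follow each other after 25 min, the first at the start | 20 h |
| Sunday's | 2.5 M | 0.840 M (in portions, 4) | 0.0400 M | the portions of reagent follow each other after 25 min, the first at the start | 20 h |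
| Thursday's | 0.80 M | 0.840 M (in portions, 4) | 0.0400 M | the portions of reagent follow each other after 25 min, the first at the start | 20 h |
| Friday's | 3.0 M | 0.840 M (in portions, 4) | 0.0400 M | the portions of reagent follow each other after 25 min, the first at the start | 20 h |
| Wednesday's | 1.5 M | 0.840 M (in portions, 4) | 0.0400 M | the portions of reagent follow each other after 25 min, the first at the start | 20 h |

| run | time / h | product / % | substrate / % |
|---|---|---|---|
| maple | 2.50 | 15.5 | 19.7 |
| maple | 8.00 | 47.3 | 9.3 |
| maple | 12.0 | 58.7 | 6.5 |
| maple | 20.0 | 73.0 | 3.5 |
| alder | 1.50 | 5.3 | 45.7 |
| alder | 4.00 | 21.2 | 26.8 |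
| alder | 8.00 | 36.6 | 16.7 |
| alder | 20.0 | 56.1 | 7.8 |

(standard deviation of a reading: 0.3 percentage points)

- the earlier runs were read with a standard deviation of 0.3 percentage points
- a reading or a percentage of product counts all its forms, free or not
- a reading of substrate is of its free form alone

- the flasks put in order of amount of product, in percent of the substrate charged, best first, at 20 h (Tuesday's / Sunday's / Thursday's / Friday's / Wednesday's)
- the same order at 4.0 h (Tuesday's / Sunday's / Thursday's / Friday's / Wednesday's)
- the amount of product, in percent of the substrate charged of the flask you put first, at 20 h
- the amount of product, in percent of the substrate charged of the flask you put last, at 20 h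

I opened the ledger on the alder run at 20.0 h. Alder was charged 0.84 M of reagent. Product took 0.617 M of it, so 0.223 M stayed unclaimed. The substrate read neither as free nor as product came to 0.397 M. That was more than the unclaimed reagent, so on my books part of it sat in some form that held no reagent.

Then I closed the books on the new flasks. Friday's had less reagent than substrate, which made reagent its limiting reagent. Its reagent charge over its substrate charge gave 28.0 %, and I called this the reagent ceiling: the percentage of product its reagent could pay for. Sunday's ceiling was 33.6 % and Wednesday's 56.0 %. The ceilings of Thursday's and Tuesday's, 105 % and 210 %, stood above a full yield. I ranked those two from the runs, where the yield at 20.0 h was 73.0 % in maple and 56.1 % in alder. So I put Tuesday's first and Friday's last, with Friday's under 28.0 %.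

The forecast gave Tuesday's > Thursday's > Wednesday's > Sunday's > Friday's at 20 h and Tuesday's > Thursday's > Wednesday's > Sunday's > Friday's at 4.0 h, with 76.5 % for the first flask and 26 % for the last. Its ground was this: “Absolute product saturates near 0.75 M, so percent yield falls steadily with substrate charged, at both 4 h and 20 h.” We parted on the level: its saturation stood near 0.75 M of product, and my ceiling stood at the 0.840 M of reagent charged.

The flasks came out as Tuesday's > Thursday's > Wednesday's > Sunday's > Friday's at 20 h and Tuesday's > Thursday's > Wednesday's > Sunday's > Friday's at 4.0 h. Tuesday's gave 75.3 % and Friday's 25.6 %.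

    substrate + reagent ⇌ loose adduct (K = 5.80 M⁻¹, k = 0.0610 M⁻¹ min⁻¹)
    capture agent + loose adduct → trapped intermediate (k = 0.00110 M⁻¹ min⁻¹)
    loose adduct → product (k = 0.00250 min⁻¹)
    substrate + product ⇌ idle adduct, settled at all times (K = 14.0 M⁻¹)

Friday's 25.6 % stood below its ceiling of 28.0 %. At 200 h Friday's gave 27.6 % of product, level with that ceiling. The neighbour was like Tuesday's but with 0.10 M of substrate, so its ceiling was 840 %, and the books ran the other way. Turning all that substrate into product would spend 11.9 % of the reagent and leave 88.1 %. At 20.0 h the neighbour gave 85.8 % product and held 88.6 % of its reagent.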